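**Plan**

- Labels: ring A carries OH at C1, the chain at C3 and the ether oxygen at C5. Ring B carries the ether oxygen at C1, OH at C2 and C4 and the chain at C6. The chain runs from C1' (on ring B) to C14' (on ring A).
- Retrosynthesis: the C1'–C2' and C13'–C14' bonds are cut together (each as the C=C bond of a Wittig reaction), then the ring B C1–O ether bond (Ullmann). The three phenols are carried as methyl ethers.
- Enabling feature: C1' and C14' are both benzylic, on C6 of ring B and C3 of ring A of one diaryl ether. They can therefore be the two formyl carbons of a rigid dialdehyde, and C2'–C13' can be a single C12 bis-ylide.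
- Forward: phenol 1 and bromide 2 give dialdehyde 3; dibromide 4 and phosphine 5 give bis-salt 6. Its bis-ylide 7 reacts with 3, through open-chain ylide 8, to close the 20-membered ring as diene 9. This is the only ring formed in the route.
- Hydrogenation to 10 and triple O-demethylation give the target 11.
- Stereochemistry: the target has no stereocentre, and the alkene geometry of 9 is erased by hydrogenation.

Key step: step 3

Assumption: compounds 1, 2, 4 and 5 are taken as purchasable; Z alkenes drawn in SMILES and unassigned carbinol centres stand for mixtures, acceptable because these elements are removed later.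

**Route**

Step 1
Reactants: 1 3-hydroxy-5-methoxybenzaldehyde; 2 2-bromo-3,5-dimethoxybenzaldehyde
Product: 3 2-(3-formyl-5-methoxyphenoxy)-3,5-dimethoxybenzaldehyde
Conditions: CuI (10 mol %), picolinic acid (20 mol %), K3PO4 (2 equiv), DMSO, 90 °C, N2
Reagents that add atoms: none
Why: Ullmann-type copper-catalysed diaryl ether synthesis, in which the ortho-formyl group activates the C–Br bond of 2, phenol 1 is unhindered, and neither non-enolisable aldehyde is harmed by anhydrous phosphate.

Step 2
Reactants: 4 1,12-dibromododecane; 5 triphenylphosphine (2.2 equiv)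
Product: 6 dodecane-1,12-diylbis(triphenylphosphonium) dibromide
Conditions: MeCN, reflux; precipitation with Et2O, drying in vacuo
Reagents that add atoms: none
Why: Double SN2 quaternisation of a primary dibromide by PPh3 (phosphonium salt formation) is routine, and the bis-salt should crystallise free of mono-salt.

Step 3
Reactants: 3 2-(3-formyl-5-methoxyphenoxy)-3,5-dimethoxybenzaldehyde; 6 dodecane-1,12-diylbis(triphenylphosphonium) dibromide
Product: 9 bis-Z macrocyclic diene trimethyl ether, via C12 bis-ylide 7 (not isolated), via open-chain formyl ylide 8 (not isolated)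
Conditions: 6, KN(SiMe3)2 (1.95–2.0 equiv), THF, −78 to 0 °C; then the ylide solution and 3 in THF added simultaneously by syringe pump to THF, rt, final about 1 mM
Reagents that add atoms: none
Why: Each ylide carbon of 7 adds to a formyl carbon to give an oxaphosphetane, whose cycloreversion delivers the C=C bond and Ph3P=O (Wittig olefination). The first olefination is intermolecular, most likely at the less hindered ring A aldehyde to give 8, and the second is an intramolecular Wittig macrocyclisation in which C2' attacks the ring B formyl carbon and closes the 20-membered ring (14 chain carbons, three ring A carbons, the ether oxygen, two ring B carbons); the opposite order converges on the same product. The closest known reaction type is the bis-Wittig cyclophane synthesis from aromatic dialdehydes and alkane-α,ω-diyl bis-ylides. No stereocentre is formed; the salt-free potassium ylide should favour Z alkenes, but the geometry is irrelevant because step 4 saturates both. The selectivity needed is 1:1 ring closure over oligomerisation, secured by pseudo-high dilution (slow co-addition so that neither partner accumulates) and by the bent diaryl ether hinge, which holds both formyl groups within reach of one C12 tether. A slight deficit of base prevents amide addition to the aldehydes.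

Step 4
Reactants: 9 bis-Z macrocyclic diene trimethyl ether
Product: 10 saturated macrocycle trimethyl ether (ring A C1-OMe, ring B C2,C4-di-OMe, (CH2)14 bridge)
Conditions: H2 (1 atm), Pd/C (10 %), EtOAc, rt
Reagents that add atoms: none
Why: Heterogeneous catalytic hydrogenation should saturate both 1,2-disubstituted styrenyl alkenes regardless of geometry, while aryl methyl ethers and the diaryl ether are inert to Pd/C and H2.

Step 5
Reactants: 10 saturated macrocycle trimethyl ether
Product: 11 target macrocycle (CNP0173380.0)
Conditions: BBr3 (6 equiv), CH2Cl2, −78 °C to rt, argon; then H2O, 0 °C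
Reagents that add atoms: none
Why: Lewis-acid ether cleavage: BBr3 coordinates each methoxy oxygen and bromide removes the methyl group by SN2, whereas the diaryl ether offers no sp3 carbon for attack and the saturated chain is inert.

**Compound list**

1 | 3-hydroxy-5-methoxybenzaldehyde | COc1cc(O)cc(C=O)c1 | starting material
2 | 2-bromo-3,5-dimethoxybenzaldehyde | COc1cc(OC)c(Br)c(C=O)c1 | starting material
3 | 2-(3-formyl-5-methoxyphenoxy)-3,5-dimethoxybenzaldehyde | COc1cc(C=O)cc(c1)Oc1c(OC)cc(OC)cc1C=O | intermediate
4 | 1,12-dibromododecane | BrCCCCCCCCCCCCBr | starting material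
5 | triphenylphosphine | c1ccc(cc1)P(c1ccccc1)c1ccccc1 | starting material
6 | dodecane-1,12-diylbis(triphenylphosphonium) dibromide | [Br-].[Br-].c1ccc(cc1)[P+](c1ccccc1)(c1ccccc1)CCCCCCCCCCCC[P+](c1ccccc1)(c1ccccc1)c1ccccc1 | intermediate
7 | C12 bis-ylide, Ph3P=CH(CH2)10CH=PPh3 | c1ccc(cc1)P(c1ccccc1)(c1ccccc1)=CCCCCCCCCCCC=P(c1ccccc1)(c1ccccc1)c1ccccc1 | intermediate (not isolated)
8 | open-chain formyl ylide, 3,5-dimethoxy-2-{3-methoxy-5-[(Z)-13-(triphenylphosphoranylidene)tridec-1-enyl]phenoxy}benzaldehyde (the ring-B-first regioisomer would serve equally) | COc1cc(/C=C\CCCCCCCCCCC=P(c2ccccc2)(c2ccccc2)c2ccccc2)cc(c1)Oc1c(OC)cc(OC)cc1C=O | intermediate (not isolated)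
9 | bis-Z macrocyclic diene trimethyl ether: 20-membered ring with C1'=C2' on ring B C6 and C13'=C14' on ring A C3, ether oxygen from ring A C5 to ring B C1, OMe at ring A C1 and ring B C2 and C4 (Z,Z drawn, any geometry acceptable) | COc1cc2cc(c1)Oc1c(OC)cc(OC)cc1/C=C\CCCCCCCCCC/C=C\2 | intermediate
10 | saturated macrocycle trimethyl ether: as 9 with a (CH2)14 bridge | COc1cc2cc(c1)Oc1c(OC)cc(OC)cc1CCCCCCCCCCCCCC2 | intermediate
11 | target: (CH2)14 chain from ring A C3 to ring B C6, ether oxygen from ring A C5 to ring B C1, OH at ring A C1 and ring B C2 and C4 | Oc1cc2cc(c1)Oc1c(O)cc(O)cc1CCCCCCCCCCCCCC2 | target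

**Step count and risks**

Total step count: 5. Longest linear sequence: 4 steps (1, 3, 4, 5 or 2, 3, 4, 5).

Steps most likely to fail:

Step 3. Intermolecular chain growth may outrun the second, ring-closing olefination, and the unstabilised ylide may be partly quenched during the long addition, giving oligomers and open-chain aldehydes. The fallback sets out from 3 and returns at 10, replacing the two-component closure by a unimolecular one. Addition of hept-6-enylmagnesium bromide (from 7-bromohept-1-ene and Mg, THF, 0 °C) to both formyl groups should give the bis-carbinol diene 1-{2-[3-(1-hydroxyoct-7-en-1-yl)-5-methoxyphenoxy]-3,5-dimethoxyphenyl}oct-7-en-1-ol F1 as a diastereomer mixture. Ring-closing metathesis with second-generation Grubbs catalyst in CH2Cl2 at 40 °C and about 1 mM should close the same 20-membered ring at C7'=C8', giving the macrocyclic diol alkene F2. H2 over Pd/C in AcOH with catalytic HClO4 should then saturate the alkene and hydrogenolyse both benzylic C–OH bonds to reach 10.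

Step 1. Coupling at the C–Br bond flanked by formyl and methoxy groups may be sluggish, so that hydrodebromination of 2 or stalling at partial conversion competes. The fallback sets out from 2 and returns at 3, moving the coupling to the carboxylic acid oxidation level, where an ortho-carboxylate strongly assists copper-mediated substitution. Pinnick oxidation of 2 (NaClO2, NaH2PO4, 2-methylbut-2-ene, t-BuOH/H2O) should give 2-bromo-3,5-dimethoxybenzoic acid F3. Ullmann condensation of F3 with 1 (Cu powder, catalytic CuI, K2CO3, pyridine, DMF, 110 °C) should give 2-(3-formyl-5-methoxyphenoxy)-3,5-dimethoxybenzoic acid F4. LiAlH4 in THF should reduce both the acid and the aldehyde to the diol {2-[3-(hydroxymethyl)-5-methoxyphenoxy]-3,5-dimethoxyphenyl}methanol F5, and MnO2 in CH2Cl2 should oxidise both benzylic alcohols to 3.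

Step 5. Demethylation may stop at mixed partial methyl ethers, or the electron-rich 1,2,4-trioxygenated ring B of the product may degrade oxidatively during the acidic work-up. The fallback sets out from 3 and returns at 11, exchanging the protecting groups before ring closure so that the last step is a neutral hydrogenation. BBr3 in CH2Cl2 on 3, where the formyl groups deactivate both rings, should give 2-(3-formyl-5-hydroxyphenoxy)-3,5-dihydroxybenzaldehyde F6. Benzyl bromide and K2CO3 in DMF should give 3,5-bis(benzyloxy)-2-[3-(benzyloxy)-5-formylphenoxy]benzaldehyde F7. The double Wittig macrocyclisation with bis-ylide 7 from 6, under the conditions of step 3, should give the tribenzyl ether of the macrocyclic diene F8. H2 over Pd/C in EtOAc/EtOH should then saturate both alkenes and cleave the three benzyl ethers in one operation to give 11.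

Further compounds
F1 | step 3 | 1-{2-[3-(1-hydroxyoct-7-en-1-yl)-5-methoxyphenoxy]-3,5-dimethoxyphenyl}oct-7-en-1-ol (diastereomer mixture) | COc1cc(cc(c1)Oc1c(OC)cc(OC)cc1C(O)CCCCCC=C)C(O)CCCCCC=C
F2 | step 3 | macrocyclic 1',14'-diol with C7'=C8' alkene, trimethyl ether (E/Z and diastereomer mixture) | COc1cc2cc(c1)Oc1c(OC)cc(OC)cc1C(O)CCCCCC=CCCCCCC2O
F3 | step 1 | 2-bromo-3,5-dimethoxybenzoic acid | COc1cc(OC)c(Br)c(c1)C(=O)O
F4 | step 1 | 2-(3-formyl-5-methoxyphenoxy)-3,5-dimethoxybenzoic acid | COc1cc(C=O)cc(c1)Oc1c(OC)cc(OC)cc1C(=O)O
F5 | step 1 | {2-[3-(hydroxymethyl)-5-methoxyphenoxy]-3,5-dimethoxyphenyl}methanol | COc1cc(CO)cc(c1)Oc1c(OC)cc(OC)cc1CO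
F6 | step 5 | 2-(3-formyl-5-hydroxyphenoxy)-3,5-dihydroxybenzaldehyde | Oc1cc(C=O)cc(c1)Oc1c(O)cc(O)cc1C=O
F7 | step 5 | 3,5-bis(benzyloxy)-2-[3-(benzyloxy)-5-formylphenoxy]benzaldehyde | O=Cc1cc(OCc2ccccc2)cc(c1)Oc1c(OCc2ccccc2)cc(OCc2ccccc2)cc1C=O
F8 | step 5 | tribenzyl ether of the bis-Z macrocyclic diene (any alkene geometry acceptable) | C(Oc1cc2cc(c1)Oc1c(OCc3ccccc3)cc(OCc3ccccc3)cc1/C=C\CCCCCCCCCC/C=C\2)c1ccccc1
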